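Assumption: (−)-epicatechin and (+)-catechin are taken as commercial chiral-pool starting materials; the target SMILES is read as epicatechin-(4β→8)-epicatechin-(4β→8)-epicatechin-(4β→8)-catechin (2,3-cis-3,4-trans extension units, 2,3-trans terminal unit) and is called the target tetramer below.

**Retrosynthetic overview**
- Target tetramer ⇐ global hydrogenolysis of its hexadeca-O-benzyl ether.
- Key step: the central interflavan bond is made last by a 2+2 union of two dimers, not by one-unit-at-a-time chain extension. The dimeric electrophile is made in the same operation by late-stage, site-selective DDQ oxidation of the lower C4–H2 of octa-O-benzyl procyanidin B2; the nucleophile is octa-O-benzyl procyanidin B1.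
- Both dimers ⇐ one monomeric C4 electrophile (4β-(2-ethoxyethoxy) tetra-O-benzylepicatechin) plus tetra-O-benzylcatechin or tetra-O-benzylepicatechin, by 4β-selective Friedel–Crafts flavanylation.
- The eight C2/C3 stereocentres come from the chiral pool; the three C4 stereocentres are set by substrate control (attack anti to the quasi-axial 3-OH).
- No ring is built: rings A, B and C of all four units come intact from the starting materials. Only the three C4–C8 bonds are formed, the two outer ones first and the central one last.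

**Route**

Step 1
Reactants: 1 (−)-epicatechin
Product: 2 5,7,3',4'-tetra-O-benzyl-(−)-epicatechin (3-OH free)
Conditions: BnBr (4.4 equiv), K2CO3 (5 equiv), DMF, −10 °C → rt, argon
Reagents that add atoms: benzyl bromide, BrCc1ccccc1
Why: Williamson etherification in which K2CO3 deprotonates only the four phenols, so the secondary 3-OH stays free and no stereocentre is touched, while low temperature and exclusion of air limit C-benzylation and C2 epimerisation.

Step 2
Reactants: 3 (+)-catechin
Product: 4 5,7,3',4'-tetra-O-benzyl-(+)-catechin (3-OH free)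
Conditions: BnBr (4.4 equiv), K2CO3 (5 equiv), DMF, −10 °C → rt, argon
Reagents that add atoms: benzyl bromide, BrCc1ccccc1
Why: The same phenol-selective Williamson etherification, which leaves the 2,3-trans stereocentres and the 3-OH untouched.

Step 3
Reactants: 2 5,7,3',4'-tetra-O-benzyl-(−)-epicatechin
Product: 5 4β-(2-ethoxyethoxy)-5,7,3',4'-tetra-O-benzylepicatechin (2,3-cis-3,4-trans)
Conditions: DDQ (2 equiv), 2-ethoxyethanol (5 equiv), CH2Cl2, rt, 2 h
Reagents that add atoms: 2-ethoxyethanol, CCOCCO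
Why: DDQ-mediated benzylic C–H oxidation (hydride abstraction) at C4 gives a cation stabilised by the trioxygenated ring A, which the alcohol traps anti to the quasi-axial 3-OH to give the 3,4-trans ether, a centre that is ionised again later so its configuration is not critical.

Step 4
Reactants: 5 4β-(2-ethoxyethoxy)-5,7,3',4'-tetra-O-benzylepicatechin; 4 5,7,3',4'-tetra-O-benzyl-(+)-catechin (3.5 equiv, excess recovered)
Product: 6 octa-O-benzyl procyanidin B1 [tetra-O-benzylepicatechin-(4β→8)-tetra-O-benzylcatechin]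
Conditions: TMSOTf (0.2 equiv), CH2Cl2, −78 °C, 10 min; sat. NaHCO3
Reagents that add atoms: none
Why: Lewis-acid-promoted SN1-type Friedel–Crafts flavanylation in which the C4 cation from 5 is attacked by the most nucleophilic position (C8) of excess 4 from the face opposite the quasi-axial 3-OH, setting the new C4 stereocentre as 4β (3,4-trans), while the excess nucleophile suppresses over-oligomerisation.

Step 5
Reactants: 5 4β-(2-ethoxyethoxy)-5,7,3',4'-tetra-O-benzylepicatechin; 2 5,7,3',4'-tetra-O-benzyl-(−)-epicatechin (3.5 equiv, excess recovered)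
Product: 7 octa-O-benzyl procyanidin B2 [tetra-O-benzylepicatechin-(4β→8)-tetra-O-benzylepicatechin]
Conditions: TMSOTf (0.2 equiv), CH2Cl2, −78 °C, 10 min; sat. NaHCO3
Reagents that add atoms: none
Why: The same TMSOTf-catalysed Friedel–Crafts flavanylation, with C8 of 2 attacking the C4 cation anti to the 3-OH to set the 4β interflavan stereocentre.

Step 6
Reactants: 7 octa-O-benzyl procyanidin B2; 6 octa-O-benzyl procyanidin B1 (2.5 equiv, excess recovered)
Product: 9 hexadeca-O-benzyl ether of the target tetramer, via dimeric 4β-(2-ethoxyethoxy) ether 8 (not isolated)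
Conditions: DDQ (1.2 equiv), 2-ethoxyethanol (3 equiv), CH2Cl2, 0 °C → rt; filter through basic Al2O3 (removes DDQ and its hydroquinone), evaporate; then crude 8 added slowly to 6, TMSOTf (0.3 equiv), 4 Å MS, CH2Cl2, −78 °C
Reagents that add atoms: none
Why: Proposed new method: DDQ should remove hydride only from the quasi-axial C4–H of the lower CH2 of 7, which is aligned with the ring A π-system, because the upper doubly benzylic C4–H is quasi-equatorial (its 4β-aryl group is quasi-axial), lies near the planes of both flanking arenes and is sterically shielded, so the alcohol-trapped dimer 8 forms site-selectively and, on TMSOTf ionisation, its cation is attacked by the upper-unit C8 of excess 6 anti to the quasi-axial 3-OH to set the last C4 stereocentre as 4β, the closest known chemistry being the DDQ/alcohol C4 oxidation of monomeric benzylated flavan-3-ols followed by Lewis-acid Friedel–Crafts flavanylation (steps 3 to 5), here applied to a dimer and telescoped.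

Step 7
Reactants: 9 hexadeca-O-benzyl ether of the target tetramer
Product: 10 epicatechin-(4β→8)-epicatechin-(4β→8)-epicatechin-(4β→8)-catechin (the target tetramer)
Conditions: H2 (1 atm), Pd(OH)2/C, THF/MeOH/H2O (20:1:1), rt; filter, lyophilise
Reagents that add atoms: none
Why: Catalytic hydrogenolysis cleaves all sixteen aryl benzyl ethers under neutral conditions that leave the acid-labile interflavan bonds, the pyran C–O bonds and all eleven stereocentres intact.

**Compound list**

1 | (−)-epicatechin, (2R,3R) | Oc1cc(O)c2c(c1)O[C@H](c1ccc(O)c(O)c1)[C@H](O)C2 | starting material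
2 | 5,7,3',4'-tetra-O-benzyl-(−)-epicatechin | O(Cc3ccccc3)c1cc(OCc3ccccc3)c2c(c1)O[C@H](c1ccc(OCc3ccccc3)c(OCc3ccccc3)c1)[C@H](O)C2 | intermediate
3 | (+)-catechin, (2R,3S) | Oc1cc(O)c2c(c1)O[C@H](c1ccc(O)c(O)c1)[C@@H](O)C2 | starting material
4 | 5,7,3',4'-tetra-O-benzyl-(+)-catechin | O(Cc3ccccc3)c1cc(OCc3ccccc3)c2c(c1)O[C@H](c1ccc(OCc3ccccc3)c(OCc3ccccc3)c1)[C@@H](O)C2 | intermediate
5 | 4β-(2-ethoxyethoxy)-5,7,3',4'-tetra-O-benzylepicatechin (3,4-trans) | O(Cc3ccccc3)c1cc(OCc3ccccc3)c2c(c1)O[C@H](c1ccc(OCc3ccccc3)c(OCc3ccccc3)c1)[C@H](O)[C@H]2OCCOCC | intermediate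
6 | octa-O-benzyl procyanidin B1, tetra-O-benzylepicatechin-(4β→8)-tetra-O-benzylcatechin | O(Cc3ccccc3)c1cc(OCc3ccccc3)c2c(c1)O[C@H](c1ccc(OCc3ccccc3)c(OCc3ccccc3)c1)[C@H](O)[C@H]2c1c(OCc3ccccc3)cc(OCc3ccccc3)c2c1O[C@H](c1ccc(OCc3ccccc3)c(OCc3ccccc3)c1)[C@@H](O)C2 | intermediate
7 | octa-O-benzyl procyanidin B2, tetra-O-benzylepicatechin-(4β→8)-tetra-O-benzylepicatechin | O(Cc3ccccc3)c1cc(OCc3ccccc3)c2c(c1)O[C@H](c1ccc(OCc3ccccc3)c(OCc3ccccc3)c1)[C@H](O)[C@H]2c1c(OCc3ccccc3)cc(OCc3ccccc3)c2c1O[C@H](c1ccc(OCc3ccccc3)c(OCc3ccccc3)c1)[C@H](O)C2 | intermediate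
8 | octa-O-benzyl procyanidin B2 carrying a 4β-(2-ethoxyethoxy) group on C4 of the lower unit | O(Cc3ccccc3)c1cc(OCc3ccccc3)c2c(c1)O[C@H](c1ccc(OCc3ccccc3)c(OCc3ccccc3)c1)[C@H](O)[C@H]2c1c(OCc3ccccc3)cc(OCc3ccccc3)c2c1O[C@H](c1ccc(OCc3ccccc3)c(OCc3ccccc3)c1)[C@H](O)[C@H]2OCCOCC | intermediate
9 | hexadeca-O-benzyl ether of the target tetramer (all sixteen phenols benzylated, four 3-OH free), tetra-O-benzylepicatechin-(4β→8)-tetra-O-benzylepicatechin-(4β→8)-tetra-O-benzylepicatechin-(4β→8)-tetra-O-benzylcatechin | O(Cc3ccccc3)c1cc(OCc3ccccc3)c2c(c1)O[C@H](c1ccc(OCc3ccccc3)c(OCc3ccccc3)c1)[C@H](O)[C@H]2c1c(OCc3ccccc3)cc(OCc3ccccc3)c2c1O[C@H](c1ccc(OCc3ccccc3)c(OCc3ccccc3)c1)[C@H](O)[C@H]2c1c(OCc3ccccc3)cc(OCc3ccccc3)c2c1O[C@H](c1ccc(OCc3ccccc3)c(OCc3ccccc3)c1)[C@H](O)[C@H]2c1c(OCc3ccccc3)cc(OCc3ccccc3)c2c1O[C@H](c1ccc(OCc3ccccc3)c(OCc3ccccc3)c1)[C@@H](O)C2 | intermediate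
10 | target tetramer, epicatechin-(4β→8)-epicatechin-(4β→8)-epicatechin-(4β→8)-catechin | Oc1cc(O)c2c(c1)O[C@H](c1ccc(O)c(O)c1)[C@H](O)[C@H]2c1c(O)cc(O)c2c1O[C@H](c1ccc(O)c(O)c1)[C@H](O)[C@H]2c1c(O)cc(O)c2c1O[C@H](c1ccc(O)c(O)c1)[C@H](O)[C@H]2c1c(O)cc(O)c2c1O[C@H](c1ccc(O)c(O)c1)[C@@H](O)C2 | target

**Totals**
Total step count: 7. Longest linear sequence: 5 steps (steps 1, 3, 5, 6, 7 from (−)-epicatechin).

**Three steps most likely to fail, each with a fallback**

Step 6 (DDQ may attack the wrong C–H or over-oxidise 7, and uncapped crude 8 may self-condense). The fallback sets out from 5 and comes back at 9. It installs the leaving group of the dimeric electrophile at the monomer stage and relies on hard/soft orthogonal activation instead of late C–H oxidation. Compound 5 is treated with 4-methylbenzenethiol and BF3·OEt2 in CH2Cl2 at −78 °C; the thiol captures the C4 cation trans to the 3-OH and gives 4β-(4-methylphenylthio)-5,7,3',4'-tetra-O-benzylepicatechin F1. F1 (3 equiv) then acts as the C8 nucleophile toward a second portion of 5 under TMSOTf at −78 °C. Its soft C–S bond is not ionised by the hard silyl Lewis acid, in the way a thioglycoside acceptor survives an imidate glycosylation, so the product is octa-O-benzyl procyanidin B2 4β-(4-methylphenyl) thioether F2. Thiophilic activation of F2 with AgBF4 in THF at 0 °C in the dark, in the presence of 6 (2.5 equiv), forms the central 4β→8 bond and gives 9. Step 7 then follows unchanged.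

Step 7 (sixteen-fold hydrogenolysis may stall at insoluble, partly debenzylated material or over-reduce). The fallback sets out from 9 and comes back at 10, and uses neither H2 nor Pd. Compound 9 is debenzylated with BCl3 and pentamethylbenzene as benzyl-cation scavenger in CH2Cl2 at −78 °C and quenched with MeOH at −78 °C. The crude polyphenol is peracetylated (Ac2O, pyridine, rt) to the eicosa-O-acetate of the target tetramer F3, which, unlike the free phenol, can be purified on silica and fully characterised. Methanolysis with K2CO3 in degassed MeOH at 0 °C under argon, followed by AcOH and Sephadex LH-20, returns 10. The interflavan bonds could cleave under the Lewis acid, which is why this is kept as the fallback.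

Step 1 (benzylation of epicatechin is low-yielding because of C-benzylation and base-induced C2 epimerisation). The fallback sets out from 4 and comes back at 2, so that all four units derive from (+)-catechin. Compound 4 is oxidised with Dess–Martin periodinane in CH2Cl2 at rt to (2R)-5,7,3',4'-tetrakis(benzyloxy)flavan-3-one F4. Reduction with LiBH(s-Bu)3 in THF at −78 °C delivers hydride to the face opposite the C2 aryl group and gives the 2,3-cis alcohol 2.

**Further compounds**

F1 | step 6 | 4β-(4-methylphenylthio)-5,7,3',4'-tetra-O-benzylepicatechin | O(Cc3ccccc3)c1cc(OCc3ccccc3)c2c(c1)O[C@H](c1ccc(OCc3ccccc3)c(OCc3ccccc3)c1)[C@H](O)[C@H]2Sc1ccc(C)cc1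
F2 | step 6 | octa-O-benzyl procyanidin B2 4β-(4-methylphenyl) thioether (sulfur on C4 of the lower unit) | O(Cc3ccccc3)c1cc(OCc3ccccc3)c2c(c1)O[C@H](c1ccc(OCc3ccccc3)c(OCc3ccccc3)c1)[C@H](O)[C@H]2c1c(OCc3ccccc3)cc(OCc3ccccc3)c2c1O[C@H](c1ccc(OCc3ccccc3)c(OCc3ccccc3)c1)[C@H](O)[C@H]2Sc1ccc(C)cc1
F3 | step 7 | eicosa-O-acetate of the target tetramer | CC(=O)Oc1cc(OC(C)=O)c2c(c1)O[C@H](c1ccc(OC(C)=O)c(OC(C)=O)c1)[C@H](OC(C)=O)[C@H]2c1c(OC(C)=O)cc(OC(C)=O)c2c1O[C@H](c1ccc(OC(C)=O)c(OC(C)=O)c1)[C@H](OC(C)=O)[C@H]2c1c(OC(C)=O)cc(OC(C)=O)c2c1O[C@H](c1ccc(OC(C)=O)c(OC(C)=O)c1)[C@H](OC(C)=O)[C@H]2c1c(OC(C)=O)cc(OC(C)=O)c2c1O[C@H](c1ccc(OC(C)=O)c(OC(C)=O)c1)[C@@H](OC(C)=O)C2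
F4 | step 1 | (2R)-5,7,3',4'-tetrakis(benzyloxy)flavan-3-one | O(Cc3ccccc3)c1cc(OCc3ccccc3)c2c(c1)O[C@H](c1ccc(OCc3ccccc3)c(OCc3ccccc3)c1)C(=O)C2
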